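The pitfall is to read the share of target off the partner charged, as if the flask stayed as it starts.

    starting material + partner → target (k1 = 0.76 M⁻¹ s⁻¹)
    starting material + 2 partner → side product (k2 = 4.7 M⁻² s⁻¹)
    2 partner → homo dimer (k3 = 0.17 M⁻¹ s⁻¹)

the same everywhere: time 4.0 min

|  | starting material | partner | remark |
|---|---|---|---|
| beta | 0.050 M | 0.0550 M | everything together at the start |
| delta | 0.050 M | 0.0550 M (fed, over 1.5 min) | all else is in the flask from the start; the feed brings no volume worth counting |
| alpha | 0.050 M (fed, over 1.5 min) | 0.0550 M | all else is in the flask from the start; the feed brings no volume worth counting |

* the best flask by share of target in target plus side product; "all alike" if 1.5 percentage points covers them all (beta / delta / alpha / all alike)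
* share of target in target plus side product at the end, beta
* share of target in target plus side product at the end, delta
* share of target in target plus side product at the end, alpha

I follow one molecule of starting material to its fork. With partner at concentration b, its chance of becoming target is F/(F+b), where F is the ratio of the target constant to the side product constant, 0.162 M: the fork concentration, a selectivity factor in concentration units. At the charge of beta that gives 74.6%. But b falls during the run, so I sum the fork along that fall, with one partner per target and 2 per side product. Leaving the homo dimer aside, this gives 0.0420 M of target and 0.006521 M of side product, a share of 86.5%.

The objection is that in beta the homo dimer step first uses partner at 0.492 of the rate of the target step. That ratio goes with b over starting material, so the homo dimer step is no even slice of the partner, and I can't sum it by hand; the figure for beta stays an estimate with this doubt open.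

Alpha runs through the same fall of b, but its starting material arrives slowly, so the homo dimer takes more of the partner while b is high. I put alpha above beta, by an amount I can't sum by hand.

In delta, the feed lasts 3.42 lifetimes of partner against the charged starting material, so b sits near a quasi-steady 0.0161 M, which gives 91.0%. Falling starting material pushes b up, but b also starts from nothing, so I keep that figure, higher than beta.

The forecast also names delta, with 86.5% for beta, 91% for delta and 86% for alpha, holding that “feeding the partner slowly into the starting material keeps that concentration low throughout”.

The flask gives delta, at 93.0%, with 86.6% for beta and 90.0% for alpha. In delta, the target step uses starting material 11 times as fast as the side product step at 1.08 min, and 58 times as fast at 4.00 min. Through F, these readings put partner at 0.0153 M and then 0.002793 M. The share in beta moves by 5 points at partner charges of 0.0322 M and 0.0775 M, so a run at such a charge is what it takes to put the forecast's figure for beta that far off.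

For the neighbour of delta charged with 0.014 M of partner, the same reckoning gives b near 0.004094 M and a share of 97.5%. That flask gives 98.2%, with 73.4% of its starting material left.

All constants stand for no real mixture; the rest is arithmetic.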